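**Plan**

1. Numbering throughout is that of tricyclo[5.4.0.0(2,8)]undecane: C1/C7 ring fusion, C2 the quaternary C–Me, C3/C5 the ester carbons, C6 the CMe2, C9=C10–C11(=O) the enone. The bicyclic precursors keep these numbers.
2. Cuts: the two ester C–O bonds and the C11 oxygen first; then the cyclobutane bond C2–C8, which opens the cage to a cis-fused cyclohexene oxide/cycloheptane-1,3-dione; then C3–C4 (Claisen condensation), C4–C5 (MeLi) and C6–C7 (Ireland–Claisen), back to a limonene-derived menthadienol and isobutyryl chloride.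
3. Forward: the cyclohexene ring comes from the chiral pool, the seven-membered 1,3-dione ring is closed by Claisen condensation, and the cyclobutane (and with it the third six-membered ring) by intramolecular epoxide opening; diol, esters and enone follow.
4. Enabling feature: C2 is the only deprotonatable γ-carbon of the C3/C5 1,3-dioxygenated seven-membered ring (C6 is quaternary) and lies 1,3-cis across the six-membered ring from C8, whose neighbour C9 takes the epoxide oxygen that later leaves to give the C9=C10 enone.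
5. Stereochemistry: C1 from the starting terpene; C7 by suprafacial [3,3] transfer; epoxide anti to the seven-membered ring; C2 and C8 by ring constraint and SN2 inversion; C3 and C5 by CBS reagent control.

Key step: step 9

Remark: compound 1 is taken as the single (1S,4R) isomer (hydroxyl cis to isopropenyl), a commercial terpene building block made from (R)-limonene.

**Route**

Step 1
Reactants: 1 (1S,4R)-1-methyl-4-(prop-1-en-2-yl)cyclohex-2-en-1-ol; 2 2-methylpropanoyl chloride
Product: 4 (1S,4R)-1-methyl-4-(prop-1-en-2-yl)cyclohex-2-en-1-yl 2-methylpropanoate, via lithium alkoxide 3 (not isolated)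
Conditions: n-BuLi, THF, −78 °C; then 2, −78 → 0 °C
Reagents that add atoms: none
Why: O-acylation of the lithium alkoxide of a hindered tertiary allylic alcohol with an acid chloride should proceed cold without allylic transposition and touches no stereocentre.

Step 2
Reactants: 4 tertiary allylic isobutyrate
Product: 8 2-methyl-2-[(1S,6R)-3-methyl-6-(prop-1-en-2-yl)cyclohex-2-en-1-yl]propanoic acid, via lithium ester enolate 5 (not isolated), via silyl ketene acetal 6 (not isolated), via trimethylsilyl ester 7 (not isolated)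
Conditions: LiN(iPr)2, THF, −78 °C; TMSCl, −78 → 60 °C; then 1 M HCl
Reagents that add atoms: none
Why: Ireland–Claisen rearrangement, in which the suprafacial [3,3] shift should deliver the quaternary C6 to C7 on the ring face that carried the C9–O bond, that is cis to the isopropenyl group on C1, while the double bond moves to C8=C9.

Step 3
Reactants: 8 acid
Product: 11 3-methyl-3-[(1S,6R)-3-methyl-6-(prop-1-en-2-yl)cyclohex-2-en-1-yl]butan-2-one, via lithium carboxylate 9 (not isolated), via dilithium gem-diolate 10 (not isolated)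
Conditions: MeLi (3.5 equiv), Et2O, 0 °C → rt; then H2O (inverse quench)
Reagents that add atoms: methyllithium, [Li]C
Why: Addition of MeLi to a lithium carboxylate stops at the gem-diolate, which should release the methyl ketone on hydrolysis (ketone synthesis from a carboxylic acid); the new methyl is the future C4.

Step 4
Reactants: 11 methyl ketone
Product: 13 3-[(1R,6R)-6-(1-hydroxypropan-2-yl)-3-methylcyclohex-2-en-1-yl]-3-methylbutan-2-one (both side-chain epimers), via alkyl-9-BBN borane 12 (not isolated)
Conditions: 9-BBN, THF, 0 °C → rt; then NaOH, H2O2, 0 °C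
Reagents that add atoms: hydrogen peroxide, OO
Why: Hydroboration–oxidation with 9-BBN is highly selective for the 1,1-disubstituted isopropenyl alkene over the trisubstituted ring alkene and places oxygen on the terminal carbon (future C3); the new C2 centre forms as an epimer mixture that is planarised in step 9.

Step 5
Reactants: 13 primary alcohol
Product: 15 2-[(1R,2R)-4-methyl-2-(2-methyl-3-oxobutan-2-yl)cyclohex-3-en-1-yl]propanoic acid (both C2 epimers), via aldehyde 14 (not isolated)
Conditions: CrO3, H2SO4, acetone, 0 °C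
Reagents that add atoms: water, O
Why: Jones oxidation should take the primary alcohol through the aldehyde hydrate to the acid and would re-oxidise any C5 carbinol formed by ketone reduction in step 4.

Step 6
Reactants: 15 keto acid
Product: 17 methyl 2-[(1R,2R)-4-methyl-2-(2-methyl-3-oxobutan-2-yl)cyclohex-3-en-1-yl]propanoate (both C2 epimers), via potassium carboxylate 16 (not isolated)
Conditions: MeI, K2CO3, DMF, rt
Reagents that add atoms: iodomethane, CI
Why: Carboxylate O-alkylation by SN2 on iodomethane.

Step 7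
Reactants: 17 keto ester
Product: 19 (1R,7R)-2,6,6,9-tetramethylbicyclo[5.4.0]undec-8-ene-3,5-dione (cis-fused; both C2 epimers), via potassium dione enolate 18 (not isolated)
Conditions: KOtBu (2.5 equiv), THF, 0 → 50 °C; then AcOH
Reagents that add atoms: none
Why: Intramolecular Claisen (Dieckmann-type) condensation, in which the methyl ketone enolate (the only enolisable side of C5, C6 being quaternary) acylates on the cis-held ester to close the seven-membered ring, driven by deprotonation of the 1,3-dione.

Step 8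
Reactants: 19 bicyclic dione
Product: 20 (1R,7S,8S,9R)-8,9-epoxy-2,6,6,9-tetramethylbicyclo[5.4.0]undecane-3,5-dione (both C2 epimers)
Conditions: mCPBA, NaHCO3, CH2Cl2, 0 °C
Reagents that add atoms: 3-chloroperoxybenzoic acid, OOC(=O)c1cccc(Cl)c1
Why: Prilezhaev epoxidation of the only alkene, where the peracid should approach the cyclohexene face opposite the cis-fused seven-membered ring (the pseudo-axial C2 substituent on C1 shields the other face), placing the epoxide oxygen anti to C2.

Step 9
Reactants: 20 epoxy dione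
Product: 23 (1R,2S,7R,8S,9R)-9-hydroxy-2,6,6,9-tetramethyltricyclo[5.4.0.0(2,8)]undecane-3,5-dione, via dilithium dianion 21 (not isolated), via dilithium alkoxide enolate 22 (not isolated)
Conditions: LiN(iPr)2 (2.6 equiv), THF, −78 → 0 °C; DMPU, 0 °C → rt; then AcOH
Reagents that add atoms: none
Why: Two equivalents of LiN(iPr)2 convert the 1,3-dione into its dianion, in which C2 is the only γ-carbon that can be deprotonated (C6 is quaternary); this localised, most nucleophilic carbon attacks the epoxide carbon C8 in an intramolecular SN2 opening. The closest known reaction types are the γ-alkylation of cyclic 1,3-dione dianions, including with epoxides, and the Stork epoxynitrile-type cyclisation of stabilised carbanions to cyclobutanes, as also used to close bicyclo[3.1.1]heptanes by enolate alkylation. The cyclobutane C1–C2–C8–C7 closes in a 4-exo-tet mode and, through the same bond, the third ring C1–C2–C8–C9–C10–C11 closes (6-endo with respect to the epoxide), with trans-diaxial (Fürst–Plattner) geometry because C2 is pseudo-axial on C1 and the epoxide oxygen lies on the opposite face. C8 is set by inversion at the epoxide carbon, C9 keeps its oxygen, and the quaternary C2 can only form with C3 pointing away from the C9–C11 bridge because the enolate double bond C2=C3 is part of the seven-membered ring. The selectivity needed is attack of C2 on C8 rather than on tertiary C9 (disfavoured for SN2 and requiring a boat), rather than O-alkylation (O3 is held trans to C1 across the enolate double bond) and rather than reaction of the delocalised C4/O5 terminus, which is far less nucleophilic than the γ-carbanion at low temperature. The strain released from the epoxide should offset the strain of the new cyclobutane.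

Step 10
Reactants: 23 tricyclic hydroxy dione
Product: 24 (1R,2S,3R,5R,7R,8S,9R)-2,6,6,9-tetramethyltricyclo[5.4.0.0(2,8)]undecane-3,5,9-triol
Conditions: (S)-Me-CBS oxazaborolidine (0.2 equiv), BH3·SMe2, THF, −20 → 0 °C; then MeOH
Reagents that add atoms: none
Why: CBS reduction, in which both ketones present the same large (quaternary C2 or C6)/small (C4H2) pair, so the (S)-oxazaborolidine–borane complex should deliver hydride in the same sense to each carbonyl and set (3R) and (5R), the trans-1,3-diol; the skeleton itself offers little facial bias because C1 and C8 flank C2 alike, which suits reagent control.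

Step 11
Reactants: 24 triol; 25 3-methylbut-2-enoyl chloride
Product: 26 (1R,2S,3R,5R,7R,8S,9R)-9-hydroxy-2,6,6,9-tetramethyltricyclo[5.4.0.0(2,8)]undecane-3,5-diyl bis(3-methylbut-2-enoate)
Conditions: 25 (4 equiv), pyridine, DMAP (cat.), CH2Cl2, 0 → 40 °C
Reagents that add atoms: none
Why: DMAP-catalysed acylation of the two secondary alcohols, the tertiary C9 alcohol being too hindered to react and pyridine (not a stronger amine) limiting deconjugation of the acyl chloride.

Step 12
Reactants: 26 tertiary alcohol diester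
Product: 28 (1R,2S,3R,5R,7R,8R)-2,6,6,9-tetramethyltricyclo[5.4.0.0(2,8)]undec-9-ene-3,5-diyl bis(3-methylbut-2-enoate), via sulfamate ester 27 (not isolated)
Conditions: Burgess reagent, benzene, 50 °C
Reagents that add atoms: none
Why: Burgess dehydration (syn elimination through the sulfamate ester) under neutral conditions avoids the cyclobutylcarbinyl cation and its Wagner–Meerwein shifts, and elimination toward C10 should give the more stable trisubstituted C9=C10 alkene since C8 is a bridgehead.

Step 13
Reactants: 28 alkene diester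
Product: 29 (1R,2R,3R,5R,7S,8R)-2,6,6,9-tetramethyl-11-oxotricyclo[5.4.0.0(2,8)]undec-9-ene-3,5-diyl bis(3-methylbut-2-enoate)
Conditions: CrO3, 3,5-dimethylpyrazole, CH2Cl2, −20 °C
Reagents that add atoms: chromium trioxide, O=[Cr](=O)=O
Why: Allylic oxidation with the CrO3–3,5-dimethylpyrazole complex, as in the pinene-to-verbenone conversion, where C11 is the only secondary allylic position of the electron-rich trisubstituted alkene (C8 is a bridgehead) and the electron-poor senecioate alkenes should react more slowly.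

**Compound list**

1 | (1S,4R)-1-methyl-4-(prop-1-en-2-yl)cyclohex-2-en-1-ol (hydroxyl cis to isopropenyl) | CC(=C)[C@@H]1CC[C@](C)(O)C=C1 | starting material
2 | 2-methylpropanoyl chloride | CC(C)C(Cl)=O | starting material
3 | lithium alkoxide of 1 | CC(=C)[C@@H]1CC[C@](C)([O-])C=C1.[Li+] | intermediate (not isolated)
4 | (1S,4R)-1-methyl-4-(prop-1-en-2-yl)cyclohex-2-en-1-yl 2-methylpropanoate | CC(=C)[C@@H]1CC[C@](C)(OC(=O)C(C)C)C=C1 | intermediate
5 | lithium enolate of ester 4 | CC(=C)[C@@H]1CC[C@](C)(OC([O-])=C(C)C)C=C1.[Li+] | intermediate (not isolated)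
6 | trimethylsilyl ketene acetal of ester 4 | CC(=C)[C@@H]1CC[C@](C)(OC(O[Si](C)(C)C)=C(C)C)C=C1 | intermediate (not isolated)
7 | trimethylsilyl ester of acid 8 | CC(=C)[C@@H]1CCC(C)=C[C@@H]1C(C)(C)C(=O)O[Si](C)(C)C | intermediate (not isolated)
8 | 2-methyl-2-[(1S,6R)-3-methyl-6-(prop-1-en-2-yl)cyclohex-2-en-1-yl]propanoic acid (side chains cis) | CC(=C)[C@@H]1CCC(C)=C[C@@H]1C(C)(C)C(O)=O | intermediate
9 | lithium carboxylate of 8 | CC(=C)[C@@H]1CCC(C)=C[C@@H]1C(C)(C)C([O-])=O.[Li+] | intermediate (not isolated)
10 | dilithium gem-diolate (MeLi adduct of 9) | CC(=C)[C@@H]1CCC(C)=C[C@@H]1C(C)(C)C(C)([O-])[O-].[Li+].[Li+] | intermediate (not isolated)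
11 | 3-methyl-3-[(1S,6R)-3-methyl-6-(prop-1-en-2-yl)cyclohex-2-en-1-yl]butan-2-one | CC(=C)[C@@H]1CCC(C)=C[C@@H]1C(C)(C)C(C)=O | intermediate
12 | B-alkyl-9-borabicyclo[3.3.1]nonane from 11 (both side-chain epimers) | CC(CB1C2CCCC1CCC2)[C@@H]1CCC(C)=C[C@@H]1C(C)(C)C(C)=O | intermediate (not isolated)
13 | 3-[(1R,6R)-6-(1-hydroxypropan-2-yl)-3-methylcyclohex-2-en-1-yl]-3-methylbutan-2-one (both side-chain epimers) | CC(CO)[C@@H]1CCC(C)=C[C@@H]1C(C)(C)C(C)=O | intermediate
14 | 2-[(1R,2R)-4-methyl-2-(2-methyl-3-oxobutan-2-yl)cyclohex-3-en-1-yl]propanal (both C2 epimers) | CC(C=O)[C@@H]1CCC(C)=C[C@@H]1C(C)(C)C(C)=O | intermediate (not isolated)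
15 | 2-[(1R,2R)-4-methyl-2-(2-methyl-3-oxobutan-2-yl)cyclohex-3-en-1-yl]propanoic acid (both C2 epimers) | CC(C(O)=O)[C@@H]1CCC(C)=C[C@@H]1C(C)(C)C(C)=O | intermediate
16 | potassium carboxylate of 15 | CC(C([O-])=O)[C@@H]1CCC(C)=C[C@@H]1C(C)(C)C(C)=O.[K+] | intermediate (not isolated)
17 | methyl 2-[(1R,2R)-4-methyl-2-(2-methyl-3-oxobutan-2-yl)cyclohex-3-en-1-yl]propanoate (both C2 epimers) | COC(=O)C(C)[C@@H]1CCC(C)=C[C@@H]1C(C)(C)C(C)=O | intermediate
18 | potassium enolate of dione 19 | [K+].[O-]C1=CC(=O)C(C)[C@@H]2CCC(C)=C[C@@H]2C1(C)C | intermediate (not isolated)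
19 | (1R,7R)-2,6,6,9-tetramethylbicyclo[5.4.0]undec-8-ene-3,5-dione (cis-fused; both C2 epimers) | O=C1CC(=O)C(C)[C@@H]2CCC(C)=C[C@@H]2C1(C)C | intermediate
20 | (1R,7S,8S,9R)-8,9-epoxy-2,6,6,9-tetramethylbicyclo[5.4.0]undecane-3,5-dione (epoxide anti to the seven-membered ring; both C2 epimers) | O=C1CC(=O)C(C)[C@@H]2CC[C@@]3(C)O[C@H]3[C@@H]2C1(C)C | intermediate
21 | dilithium dianion of 20 (C2=C3 and C4=C5 enolates) | [Li+].[Li+].[O-]C1=CC([O-])=C(C)[C@@H]2CC[C@@]3(C)O[C@H]3[C@@H]2C1(C)C | intermediate (not isolated)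
22 | dilithium salt of 23 (C9 alkoxide and dione enolate) | [Li+].[Li+].[O-]C1=CC(=O)[C@@]2(C)[C@@H]3CC[C@@](C)([O-])[C@H]2[C@@H]3C1(C)C | intermediate (not isolated)
23 | (1R,2S,7R,8S,9R)-9-hydroxy-2,6,6,9-tetramethyltricyclo[5.4.0.0(2,8)]undecane-3,5-dione | O=C1CC(=O)[C@@]2(C)[C@@H]3CC[C@@](C)(O)[C@H]2[C@@H]3C1(C)C | intermediate
24 | (1R,2S,3R,5R,7R,8S,9R)-2,6,6,9-tetramethyltricyclo[5.4.0.0(2,8)]undecane-3,5,9-triol | O[C@@H]1C[C@@H](O)[C@@]2(C)[C@@H]3CC[C@@](C)(O)[C@H]2[C@@H]3C1(C)C | intermediate
25 | 3-methylbut-2-enoyl chloride | CC(C)=CC(Cl)=O | starting material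
26 | (1R,2S,3R,5R,7R,8S,9R)-9-hydroxy-2,6,6,9-tetramethyltricyclo[5.4.0.0(2,8)]undecane-3,5-diyl bis(3-methylbut-2-enoate) | CC(C)=CC(=O)O[C@@H]1C[C@@H](OC(=O)C=C(C)C)[C@@]2(C)[C@@H]3CC[C@@](C)(O)[C@H]2[C@@H]3C1(C)C | intermediate
27 | C9 N-(methoxycarbonyl)sulfamate ester of 26, triethylammonium salt | CC(C)=CC(=O)O[C@@H]1C[C@@H](OC(=O)C=C(C)C)[C@@]2(C)[C@@H]3CC[C@@](C)(OS(=O)(=O)[N-]C(=O)OC)[C@H]2[C@@H]3C1(C)C.CC[NH+](CC)CC | intermediate (not isolated)
28 | (1R,2S,3R,5R,7R,8R)-2,6,6,9-tetramethyltricyclo[5.4.0.0(2,8)]undec-9-ene-3,5-diyl bis(3-methylbut-2-enoate) | CC(C)=CC(=O)O[C@@H]1C[C@@H](OC(=O)C=C(C)C)[C@@]2(C)[C@@H]3CC=C(C)[C@H]2[C@@H]3C1(C)C | intermediate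
29 | (1R,2R,3R,5R,7S,8R)-2,6,6,9-tetramethyl-11-oxotricyclo[5.4.0.0(2,8)]undec-9-ene-3,5-diyl bis(3-methylbut-2-enoate) | CC(C)=CC(=O)O[C@@H]1C[C@@H](OC(=O)C=C(C)C)[C@@]2(C)[C@@H]3C(=O)C=C(C)[C@H]2[C@@H]3C1(C)C | target

**Summary**

Total step count: 13. Longest linear sequence: 13 steps (1 → 29). No protecting groups are used.

**Steps most likely to fail**

Step 9. The risk is incomplete γ-deprotonation at the hindered C2 methine, or a four-membered ring closure slow enough that the stabilised enolate terminus (C4 or O5) opens the epoxide in a five-membered mode. The fallback replaces the dianion by the cross-conjugated enolate of a cycloheptenone in which C2–H is the only acidic hydrogen.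
- It sets out from dione 19. O-methylation with TMSCHN2 in MeOH at the less hindered C3 oxygen should give the vinylogous ester 3-methoxy-2,6,6,9-tetramethylbicyclo[5.4.0]undeca-3,8-dien-5-one F1.
- LiAlH4 reduction of C5=O and acidic work-up (Stork–Danheiser transposition) should give 2,6,6,9-tetramethylbicyclo[5.4.0]undeca-4,8-dien-3-one F2.
- mCPBA should epoxidise only the electron-rich C8=C9 alkene, giving the epoxy enone F3.
- LiN(iPr)2 in THF (−78 → 0 °C) forms the C2 enolate, which should close the cyclobutane as in step 9 to the tricyclic enone 9-hydroxy-2,6,6,9-tetramethyltricyclo[5.4.0.0(2,8)]undec-4-en-3-one F4.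
- Copper-catalysed conjugate borylation (CuCl, NaOtBu, a chiral bisphosphine whose antipode is chosen for the 5R product, B2pin2, MeOH) gives the C5 boronate F5, which NaBO3 oxidises to the (5R)-5,9-dihydroxy-3-ketone F6.
- Hydroxyl-directed anti reduction with Me4NBH(OAc)3 then gives triol 24, where the route is rejoined.

Step 10. The risk is weak facial discrimination by the catalyst at two very hindered ketones, or a chelate-directed second hydride transfer that gives the cis-diol. The fallback sets out from hydroxy dione 23 and uses asymmetric hydrogenation with RuCl2[(S)-BINAP] (H2, MeOH). There the 1,3-dicarbonyl chelate, not the size difference of the flanking groups, controls the first reduction, and the resulting β-hydroxy ketone is reduced in the matched sense to the anti-diol. The (S)-ligand is chosen by analogy with β-keto ester reductions, allowing for the reversed CIP priorities. It returns to the route at triol 24 and makes no new isolated compound.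

Step 13. The risk is poor site selectivity: competing oxidation at the allylic methyl groups of the two senecioates, or over-oxidation. The fallback carries out dehydration and allylic oxidation before the senecioates are installed.
- It sets out from triol 24. Ac2O, DMAP and pyridine acetylate the two secondary alcohols to the 3,5-diacetate F7.
- Burgess reagent gives the C9=C10 alkene diacetate F8.
- CrO3/3,5-dimethylpyrazole gives the enone diacetate F9.
- K2CO3 in MeOH gives (3R,5R)-3,5-dihydroxy-2,6,6,9-tetramethyltricyclo[5.4.0.0(2,8)]undec-9-en-11-one F10.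
- Acylation with 25 under the conditions of step 11 then gives the target 29 directly.

Further compounds
F1 | step 9 | 3-methoxy-2,6,6,9-tetramethylbicyclo[5.4.0]undeca-3,8-dien-5-one (cis-fused, configuration as in 19) | O=C1C=C(OC)C(C)[C@@H]2CCC(C)=C[C@@H]2C1(C)C
F2 | step 9 | 2,6,6,9-tetramethylbicyclo[5.4.0]undeca-4,8-dien-3-one (cis-fused) | C1=CC(=O)C(C)[C@@H]2CCC(C)=C[C@@H]2C1(C)C
F3 | step 9 | 8,9-epoxy-2,6,6,9-tetramethylbicyclo[5.4.0]undec-4-en-3-one (epoxide anti to the seven-membered ring) | C1=CC(=O)C(C)[C@@H]2CC[C@@]3(C)O[C@H]3[C@@H]2C1(C)C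
F4 | step 9 | 9-hydroxy-2,6,6,9-tetramethyltricyclo[5.4.0.0(2,8)]undec-4-en-3-one (configuration as in 23) | C1=CC(=O)[C@@]2(C)[C@@H]3CC[C@@](C)(O)[C@H]2[C@@H]3C1(C)C
F5 | step 9 | 9-hydroxy-2,6,6,9-tetramethyl-5-(4,4,5,5-tetramethyl-1,3,2-dioxaborolan-2-yl)tricyclo[5.4.0.0(2,8)]undecan-3-one (boron in the position of the later 5R hydroxyl) | CC1(C)OB(OC1(C)C)[C@@H]2CC(=O)[C@@]3(C)[C@@H]4CC[C@@](C)(O)[C@H]3[C@@H]4C2(C)C
F6 | step 9 | (5R)-5,9-dihydroxy-2,6,6,9-tetramethyltricyclo[5.4.0.0(2,8)]undecan-3-one | O[C@@H]1CC(=O)[C@@]2(C)[C@@H]3CC[C@@](C)(O)[C@H]2[C@@H]3C1(C)C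
F0 | step 10 | none | none
F7 | step 13 | 9-hydroxy-2,6,6,9-tetramethyltricyclo[5.4.0.0(2,8)]undecane-3,5-diyl diacetate (configuration as in 24) | CC(=O)O[C@@H]1C[C@@H](OC(C)=O)[C@@]2(C)[C@@H]3CC[C@@](C)(O)[C@H]2[C@@H]3C1(C)C
F8 | step 13 | 2,6,6,9-tetramethyltricyclo[5.4.0.0(2,8)]undec-9-ene-3,5-diyl diacetate | CC(=O)O[C@@H]1C[C@@H](OC(C)=O)[C@@]2(C)[C@@H]3CC=C(C)[C@H]2[C@@H]3C1(C)C
F9 | step 13 | 2,6,6,9-tetramethyl-11-oxotricyclo[5.4.0.0(2,8)]undec-9-ene-3,5-diyl diacetate | CC(=O)O[C@@H]1C[C@@H](OC(C)=O)[C@@]2(C)[C@@H]3C(=O)C=C(C)[C@H]2[C@@H]3C1(C)C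
F10 | step 13 | (3R,5R)-3,5-dihydroxy-2,6,6,9-tetramethyltricyclo[5.4.0.0(2,8)]undec-9-en-11-one | O[C@@H]1C[C@@H](O)[C@@]2(C)[C@@H]3C(=O)C=C(C)[C@H]2[C@@H]3C1(C)C
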